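**Retrosynthetic overview**

1. Target 18 ← allylic oxidation, acetonide removal, anisoylation and i‑Pr addition ← ketol 14 ← epoxidation/SmI2 opening of dienone 12; C4, C5 and C6 are all set by reagent approach anti to the C1 methyl.
2. 12 ← resolved hydroxy dienedione 10 (= 8) ← one‑pot [5+2] cycloaddition/E1cB opening of 4‑methyl‑3‑oxidopyrylium 6 with 3‑methylcyclopent‑2‑enone 5. This forms C5–C6 and C1–C10 and closes the seven‑membered ring onto the bought cyclopentane.
3. Enabling feature: in the cycloheptenone ring, C6–C7=C8(CH3)–C9(=O)–C10 is the carbon row C6–C5–C4(CH3)–C3(O)–C2 of a 3‑oxidopyrylium whose ring oxygen bridges C6 and C10. In the cyclopentane, the C4 carbinol is a latent C=O, so C5/C1 are the α/β carbons of 3‑methylcyclopentenone, polarity‑matched to the ylide.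
4. The bridge oxygen stays on C10 after the E1cB opening; the C6 oxygen is put back by epoxidation on the opposite face, which also allows H‑5 to be set trans.
5. Ylide precursor 4 comes from methyl 3‑methyl‑2‑furoate by reduction, Achmatowicz dearomatization and acetylation. Absolute configuration comes from a covalent resolution of 8.

Key step: step 4

Remark on numbering: daucane locants are used for the bicyclic compounds. C1 = quaternary ring‑fusion carbon (CH3), C2/C3 = CH2CH2, C4 = carbinol carbon bearing isopropyl (ketone before step 11), C5 = ring‑fusion CH, C6 = acyloxy carbon, C7=C8(CH3), C9 = ketone carbon, C10 = secondary carbinol. "Syn/anti" refers to the C1 methyl. In 18: H‑5 anti (trans fusion), 4‑OH syn, 10‑OH syn, 6‑O‑anisoyl anti.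

Assumption: 3, 4, 7 and 8 are racemic; the SMILES of 7 and 8 show the enantiomer carried on after the resolution in steps 5 and 6.

**Step 1**
Reactants: 1 methyl 3‑methylfuran‑2‑carboxylate
Product: 2 (3‑methylfuran‑2‑yl)methanol
Conditions: LiAlH4, THF, 0 °C
Reagents that add atoms: none
Why: Hydride reduction of an ester to the primary alcohol; no stereocentre is involved.

**Step 2**
Reactants: 2 (3‑methylfuran‑2‑yl)methanol
Product: 3 6‑hydroxy‑4‑methyl‑2H‑pyran‑3(6H)‑one (racemic hemiacetal)
Conditions: NBS, NaHCO3, NaOAc, THF/H2O 4:1, 0 °C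
Reagents that add atoms: water, O
Why: Achmatowicz rearrangement (oxidative dearomatization of the furan, water addition, ring opening and recyclization to the pyranone); the hemiacetal centre forms racemic and is destroyed in step 4.

**Step 3**
Reactants: 3 6‑hydroxy‑4‑methyl‑2H‑pyran‑3(6H)‑one
Product: 4 4‑methyl‑5‑oxo‑5,6‑dihydro‑2H‑pyran‑2‑yl acetate (racemic)
Conditions: Ac2O, pyridine, DMAP (cat.), CH2Cl2, 0 °C
Reagents that add atoms: acetic anhydride, CC(=O)OC(C)=O
Why: O‑Acetylation of the lactol turns the anomeric OH into the leaving group needed for ylide formation; no stereocentre that survives is set.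

**Step 4**
Reactants: 4 4‑methyl‑5‑oxo‑5,6‑dihydro‑2H‑pyran‑2‑yl acetate; 5 3‑methylcyclopent‑2‑en‑1‑one (5 equiv)
Product: 8 racemic 10‑hydroxy dienedione (C4 ketone conjugated through C5=C6–C7=C8(CH3) to the C9 ketone; 10‑OH syn to the C1 methyl), via oxidopyrylium ylide 6 (not isolated), via endo cycloadduct 7 (not isolated)
Conditions: i‑Pr2NEt (slow addition), MeCN, 60 °C; then DBU, 0 °C to rt
Reagents that add atoms: none
Why: i‑Pr2NEt removes AcOH from 4 to give the aromatic betaine 6, which adds suprafacially through its C2/C6 termini to the C=C bond of 5 in an oxidopyrylium–alkene [5+2] cycloaddition (the known reaction of acetoxypyranones with enones); this one event closes the seven‑membered carbocycle, as the 8‑oxabicyclo[3.2.1]octenone 7, by concerted asynchronous formation of C1–C10 and C5–C6. Regiochemistry follows the polarity of both partners: the nucleophilic ylide carbon next to the oxido group (future C10) bonds to the enone β‑carbon (future C1, the quaternary centre) and the other terminus (future C6) to the α‑carbon (future C5). The endo transition state (cyclopentanone carbonyl under the dipole, β‑methyl towards the oxygen bridge) puts the bridge oxygen syn to the C1 methyl, so C1 and C10 are set relative to each other, while C5/C6 arise cis as any suprafacial addition to a cyclopentene must give. DBU then removes H‑5 (α to the C4 ketone) and expels the β‑oxygen at C6 (E1cB), which opens the bridge, leaves its oxygen as the 10‑OH and flattens C5/C6 so both can be rebuilt on the opposite face. The step needs regiocontrol (push–pull polarity), endo over exo (secondary orbital overlap; exo would give only the separable C10 epimer) and cycloaddition over ylide dimerization (excess 5, slow base addition); the product is racemic and is resolved in steps 5 and 6.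

**Step 5**
Reactants: 8 racemic 10‑hydroxy dienedione
Product: 9 10‑O‑[(S)‑2‑methoxy‑2‑phenylacetyl] ester of the enantiomer of 8 with the target configuration at C1 and C10 (single diastereomer after separation)
Conditions: (S)‑O‑methylmandelic acid, DCC, DMAP (cat.), CH2Cl2, 0 °C to rt; separation of diastereomers (SiO2 or crystallization)
Reagents that add atoms: (S)‑2‑methoxy‑2‑phenylacetic acid, CO[C@@H](c1ccccc1)C(O)=O
Why: Steglich esterification gives two diastereomeric esters that are separated (classical covalent resolution); no centre of 8 is touched, and the absolute configuration of the collected diastereomer is to be assigned on the ester (X‑ray or NMR anisotropy of the O‑methylmandelate).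

**Step 6**
Reactants: 9 O‑methylmandelate ester
Product: 10 enantiopure 10‑hydroxy dienedione (same constitution as 8)
Conditions: K2CO3 (cat.), MeOH, 0 °C
Reagents that add atoms: none
Why: Base‑catalysed transesterification (methanolysis) of the activated α‑acyloxy ketone removes the auxiliary; short reaction at 0 °C is meant to leave C10 unepimerized.

**Step 7**
Reactants: 10 enantiopure 10‑hydroxy dienedione
Product: 11 9,10‑trans‑diol (9‑OH anti, 10‑OH syn to the C1 methyl; C4 dienone intact)
Conditions: Me4NBH(OAc)3, MeCN/AcOH 1:1, −20 °C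
Reagents that add atoms: none
Why: Hydroxyl‑directed triacetoxyborohydride reduction (Saksena–Evans type): ligand exchange at 10‑OH and internal hydride delivery reduce only the α‑hydroxy ketone to the anti diol and leave the C4 dienone; the new C9 centre is temporary and removed in step 14.

**Step 8**
Reactants: 11 9,10‑trans‑diol
Product: 12 9,10‑O‑isopropylidene dienone
Conditions: 2,2‑dimethoxypropane, PPTS (cat.), CH2Cl2, rt
Reagents that add atoms: 2,2‑dimethoxypropane, COC(C)(C)OC
Why: Acid‑catalysed transketalization; the flexible seven‑membered ring should accommodate the trans‑fused dioxolane, which masks C9/C10 through steps 9–12.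

**Step 9**
Reactants: 12 9,10‑O‑isopropylidene dienone
Product: 13 5,6‑epoxy ketone (epoxide oxygen anti to the C1 methyl)
Conditions: 30% H2O2, NaOH (cat.), MeOH, 0 °C
Reagents that add atoms: hydrogen peroxide, OO
Why: Weitz–Scheffer nucleophilic epoxidation: hydroperoxide adds to C6, the β‑carbon of the C4 dienone (the δ‑carbon C8 is fully substituted), and the enolate closes the epoxide on the face anti to the pseudo‑axial C1 methyl, which sets the C6 oxygen.

**Step 10**
Reactants: 13 5,6‑epoxy ketone
Product: 14 trans‑fused 6‑hydroxy ketone (H‑5 and 6‑OH both anti to the C1 methyl)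
Conditions: SmI2 (2.2 equiv), THF/MeOH, −78 °C
Reagents that add atoms: none
Why: SmI2 reduction of an α,β‑epoxy ketone to the β‑hydroxy ketone: the C4 ketyl cleaves the C5–O bond, C6 keeps its oxygen and configuration, and H‑5 is set by kinetic protonation of the Sm(III) enolate anti to the pseudo‑axial C1 methyl, as in kinetic protonation of ring‑fusion enolates next to an angular methyl in steroidal 15‑ketones.

**Step 11**
Reactants: 14 trans‑fused 6‑hydroxy ketone
Product: 15 4,6‑diol (4‑isopropyl, 4‑OH syn to the C1 methyl)
Conditions: i‑PrMgCl (4 equiv), CeCl3 (4 equiv), THF, −78 to −20 °C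
Reagents that add atoms: isopropylmagnesium chloride, CC(C)[Mg]Cl
Why: Organocerium (Imamoto) 1,2‑addition to the only carbonyl present: the first equivalent forms the C6 alkoxide, and its chelate with C4=O together with the pseudo‑axial C1 methyl should direct isopropyl to the face of H‑5, which places 4‑OH syn to the methyl.

**Step 12**
Reactants: 15 4,6‑diol
Product: 16 6‑O‑(4‑methoxybenzoyl) acetonide
Conditions: 4‑methoxybenzoyl chloride, pyridine, DMAP, CH2Cl2, 0 °C to rt
Reagents that add atoms: 4‑methoxybenzoyl chloride, COc1ccc(cc1)C(Cl)=O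
Why: DMAP‑catalysed acylation of the secondary allylic 6‑OH; the tertiary 4‑OH does not react and no stereocentre changes.

**Step 13**
Reactants: 16 6‑O‑(4‑methoxybenzoyl) acetonide
Product: 17 6‑O‑(4‑methoxybenzoyl) 4,9,10‑triol
Conditions: AcOH/H2O 4:1, 40 °C
Reagents that add atoms: none
Why: Acid‑catalysed acetal hydrolysis; the strained trans‑dioxolane should cleave under conditions that spare the allylic ester and the tertiary alcohol.

**Step 14**
Reactants: 17 6‑O‑(4‑methoxybenzoyl) 4,9,10‑triol
Product: 18 target (CNP0299970.1)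
Conditions: activated MnO2, CH2Cl2, rt
Reagents that add atoms: none
Why: MnO2 oxidizes only the allylic secondary alcohol at C9 (allylic to C7=C8), not the saturated 10‑OH or the tertiary 4‑OH, which restores the enone with all five stereocentres in place.

**Compound list**

1 | methyl 3‑methylfuran‑2‑carboxylate | COC(=O)c1occc1C | starting material
2 | (3‑methylfuran‑2‑yl)methanol | OCc1occc1C | intermediate
3 | 6‑hydroxy‑4‑methyl‑2H‑pyran‑3(6H)‑one (racemic) | O=C1COC(O)C=C1C | intermediate
4 | 4‑methyl‑5‑oxo‑5,6‑dihydro‑2H‑pyran‑2‑yl acetate (racemic) | CC(=O)OC1OCC(=O)C(C)=C1 | intermediate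
5 | 3‑methylcyclopent‑2‑en‑1‑one | CC1=CC(=O)CC1 | starting material
6 | 4‑methyl‑3‑oxidopyrylium (betaine, not isolated) | Cc1cc[o+]cc1[O-] | intermediate
7 | endo [5+2] cycloadduct: 8‑oxabicyclo[3.2.1]oct‑3‑en‑2‑one fused to cyclopentanone, 6,10‑oxygen bridge syn to C1 methyl, H‑5 syn (racemic, not isolated) | O=C1C(C)=C[C@H]2O[C@@H]1[C@@]3(C)CCC(=O)[C@@H]23 | intermediate
8 | 10‑hydroxy dienedione, 4‑hydroxy‑3a,6‑dimethyl‑2,3,3a,4‑tetrahydroazulene‑1,5‑dione, 10‑OH syn to C1 methyl (racemic) | O=C1CC[C@@]2(C)C1=CC=C(C)C(=O)[C@@H]2O | intermediate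
9 | 10‑O‑[(S)‑2‑methoxy‑2‑phenylacetyl] ester of 10 | O=C1CC[C@@]2(C)C1=CC=C(C)C(=O)[C@@H]2OC(=O)[C@@H](OC)c3ccccc3 | intermediate
10 | 10‑hydroxy dienedione, single enantiomer | O=C1CC[C@@]2(C)C1=CC=C(C)C(=O)[C@@H]2O | intermediate
11 | 9,10‑trans‑diol dienone (9‑OH anti, 10‑OH syn to C1 methyl) | O=C1CC[C@@]2(C)C1=CC=C(C)[C@@H](O)[C@@H]2O | intermediate
12 | 9,10‑O‑isopropylidene dienone | O=C1CC[C@@]2(C)C1=CC=C(C)[C@H]3OC(C)(C)O[C@H]23 | intermediate
13 | 5,6‑epoxy ketone (epoxide anti to C1 methyl) | O=C1CC[C@@]2(C)[C@]13O[C@H]3C=C(C)[C@H]4OC(C)(C)O[C@H]24 | intermediate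
14 | trans‑fused 6‑hydroxy‑9,10‑O‑isopropylidene 4‑ketone | O=C1CC[C@@]2(C)[C@H]1[C@@H](O)C=C(C)[C@H]3OC(C)(C)O[C@H]23 | intermediate
15 | 4‑isopropyl 4,6‑diol, 9,10‑O‑isopropylidene | CC(C)[C@]1(O)CC[C@@]2(C)[C@H]1[C@@H](O)C=C(C)[C@H]3OC(C)(C)O[C@H]23 | intermediate
16 | 6‑O‑(4‑methoxybenzoyl) 4‑ol, 9,10‑O‑isopropylidene | CC(C)[C@]1(O)CC[C@@]2(C)[C@H]1[C@@H](OC(=O)c4ccc(OC)cc4)C=C(C)[C@H]3OC(C)(C)O[C@H]23 | intermediate
17 | 6‑O‑(4‑methoxybenzoyl) 4,9,10‑triol | CC(C)[C@]1(O)CC[C@@]2(C)[C@H]1[C@@H](OC(=O)c3ccc(OC)cc3)C=C(C)[C@@H](O)[C@@H]2O | intermediate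
18 | target: 6‑O‑(4‑methoxybenzoyl)‑4,10‑dihydroxydauc‑7‑en‑9‑one (H‑5 anti, 4‑OH syn, 10‑OH syn, 6‑O anti to C1 methyl) | COc1ccc(C(=O)O[C@H]2C=C(C)C(=O)[C@H](O)[C@@]3(C)CC[C@@](O)(C(C)C)[C@H]23)cc1 | target

**Step count and risks**

Total step count: 14. Longest linear sequence: 14 steps (from 1; 5 enters at step 4).

Steps most likely to fail:

1. Step 4 (key step). The trisubstituted enone 5 may add too slowly, so that the ylide is lost by dimerization, or endo/exo control may be poor. The fallback activates the dipolarophile with a removable ester on the future C5. It sets out from 4 and 5. α‑Iodination of 5 (I2, pyridine, CH2Cl2) gives 2‑iodo‑3‑methylcyclopent‑2‑en‑1‑one F1. Palladium‑catalysed methoxycarbonylation (CO, MeOH, Et3N, PdCl2(PPh3)2) gives methyl 2‑methyl‑5‑oxocyclopent‑1‑ene‑1‑carboxylate F2. Cycloaddition of this doubly activated alkene with the ylide from 4 gives the β‑keto ester cycloadduct F3. Krapcho dealkoxycarbonylation (LiCl, wet DMSO, 120 °C) then releases the C5 enolate, which undergoes the same E1cB opening. The fallback comes back to the route at 8.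

2. Step 10. The samarium enolate may be protonated from the face of the methyl group (cis‑fused ketol), or the ketol may dehydrate.

3. Step 11. The branched Grignard reagent may enolize or reduce the hindered ketone, or the aldolate may undergo retro‑aldol cleavage. The fallback uses an sp2 nucleophile without β‑hydrogens. It sets out from 14. Isopropenylmagnesium bromide/CeCl3 (THF, −78 °C) gives the isopropenyl carbinol F4. Hydrogenation of its 1,1‑disubstituted alkene with Wilkinson's catalyst (H2, (Ph3P)3RhCl, benzene), which should leave the trisubstituted ring alkene, comes back to the route at 15.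

**Further compounds**

F1 | step 4 | 2‑iodo‑3‑methylcyclopent‑2‑en‑1‑one | CC1=C(I)C(=O)CC1
F2 | step 4 | methyl 2‑methyl‑5‑oxocyclopent‑1‑ene‑1‑carboxylate | COC(=O)C1=C(C)CCC1=O
F3 | step 4 | β‑keto ester cycloadduct (7 with CO2CH3 in place of H‑5, racemic) | O=C1C(C)=C[C@H]2O[C@@H]1[C@@]3(C)CCC(=O)[C@@]23C(=O)OC
F4 | step 11 | 4‑isopropenyl 4,6‑diol, 9,10‑O‑isopropylidene | C=C(C)[C@]1(O)CC[C@@]2(C)[C@H]1[C@@H](O)C=C(C)[C@H]3OC(C)(C)O[C@H]23
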